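The meta-related oxygens of ring A (on C5, C7 and C8a) match the polarity of an electron-rich diene joined to a β-oxygenated enone. Ring A is therefore made last by [4+2] cycloaddition. C5–C8 come from a prenylated 1,1-dimethoxy-3-silyloxydiene. C4a–C8a is the C=C bond of an enantiopure (S)-2-aryl-2,3-dihydropyran-4-one that already holds rings B and C and the C2 stereocentre. One operation forms C4a–C5 and C8–C8a, closes ring A and aromatises it, with 5-OMe, free 7-OH and 8-prenyl in place. The dienophile carries a phenylsulfinyl group on the future C4a rather than a halogen, because it activates more strongly and leaves by thermal syn elimination without base.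

Key step: step 8

Design remark: in any cycloadduct of this type, the substituent on C4a and H-8a are cis, and H-8a is not acidic. A 4a-halide would have no anti-periplanar hydrogen, so it would need a base, and that base could expel O1 and open ring C. A sulfoxide uses exactly this cis geometry for a neutral Ei elimination. The ring skeleton of the dienophile is unchanged, and a 5-bromo analogue appears only in a fallback.

Assumption: Ti(OiPr)4/(S)-BINOL is taken to direct the diene to the Si face of the aryl aldehyde, the sense this catalyst family shows in allylations and aldol additions. Si-face attack gives (S). The (R)-ligand would be used if the sense proved opposite.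

Step 1
Reactants: 1 isovanillin (3-hydroxy-4-methoxybenzaldehyde)
Product: 2 3-(tert-butyldimethylsilyloxy)-4-methoxybenzaldehyde
Conditions: TBSCl, imidazole, DMF, rt
Reagents that add atoms: tert-butyldimethylsilyl chloride, CC(C)(C)[Si](C)(C)Cl
Why: Standard imidazole-promoted silylation of a phenol, which masks the acidic 3'-OH from the titanium catalyst, the diene and the later O-methylation.

Step 2
Reactants: 2 3-(tert-butyldimethylsilyloxy)-4-methoxybenzaldehyde; 3 (E)-1-methoxy-3-(trimethylsilyloxy)buta-1,3-diene
Product: 5 (S)-2-[3-(tert-butyldimethylsilyloxy)-4-methoxyphenyl]-2,3-dihydro-4H-pyran-4-one, via silylated aldol adduct 4 (not isolated)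
Conditions: (S)-BINOL (20 mol %), Ti(OiPr)4 (10 mol %), 4 Å MS, Et2O, −20 °C; then CF3CO2H, CH2Cl2, 0 °C; aq NaHCO3
Reagents that add atoms: none
Why: Titanium–BINOLate-catalysed asymmetric hetero-Diels–Alder reaction (Mukaiyama aldol addition, then acid-induced cyclisation with loss of methanol), well established for aryl aldehydes; the chiral Lewis acid exposes the Si face of the aldehyde and so sets C2 as (S), and crystallisation of 5 can raise the enantiomeric purity if needed.

Step 3
Reactants: 5 (S)-2-[3-(tert-butyldimethylsilyloxy)-4-methoxyphenyl]-2,3-dihydro-4H-pyran-4-one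
Product: 6 (S)-2-[3-(tert-butyldimethylsilyloxy)-4-methoxyphenyl]-5-(phenylthio)-2,3-dihydro-4H-pyran-4-one
Conditions: PhSCl, 2,6-lutidine, CH2Cl2, −78 to 0 °C
Reagents that add atoms: benzenesulfenyl chloride, ClSc1ccccc1
Why: Electrophilic α-sulfenylation of a β-alkoxy enone, the sulfur counterpart of the routine α-halogenation of dihydropyranones; the push–pull carbon C5 is far more nucleophilic than ring B, and the weak hindered base leaves H-3 and therefore C2 untouched.

Step 4
Reactants: 6 (S)-2-[3-(tert-butyldimethylsilyloxy)-4-methoxyphenyl]-5-(phenylthio)-2,3-dihydro-4H-pyran-4-one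
Product: 7 (2S)-2-[3-(tert-butyldimethylsilyloxy)-4-methoxyphenyl]-5-(phenylsulfinyl)-2,3-dihydro-4H-pyran-4-one (both epimers at sulfur)
Conditions: mCPBA (1.0 equiv), CH2Cl2, −78 to −30 °C
Reagents that add atoms: 3-chloroperbenzoic acid, O=C(OO)c1cccc(Cl)c1
Why: Chemoselective sulfide-to-sulfoxide oxidation with one equivalent of peracid at low temperature; the acceptor-substituted C5=C6 bond and the arene are inert, and the sulfur centre needs no control because it is expelled in step 8.

Step 5
Reactants: 8 5-methylhex-4-enoic acid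
Product: 9 5-methylhex-4-enoyl chloride
Conditions: (COCl)2, DMF (cat.), CH2Cl2, 0 °C to rt
Reagents that add atoms: oxalyl chloride, O=C(Cl)C(=O)Cl
Why: Acid chloride formation through a Vilsmeier-type chloroiminium catalyst under conditions that leave the trisubstituted alkene alone.

Step 6
Reactants: 9 5-methylhex-4-enoyl chloride; 10 1,1-dimethoxyethene
Product: 11 1,1-dimethoxy-7-methylocta-1,6-dien-3-one
Conditions: 10 (2.2 equiv), Et2O, 0 °C to reflux
Reagents that add atoms: none
Why: C-acylation of a ketene acetal, known for simple acid chlorides; the second equivalent of 10 takes up HCl, so no amine is present that could turn 9 into a ketene.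

Step 7
Reactants: 11 1,1-dimethoxy-7-methylocta-1,6-dien-3-one
Product: 13 (3Z)-1,1-dimethoxy-7-methyl-3-(trimethylsilyloxy)octa-1,3,6-triene, via lithium dienolate 12 (not isolated)
Conditions: LiN(iPr)2, THF, −78 °C; Me3SiCl, −78 to 0 °C; pentane, filtration, used without chromatography
Reagents that add atoms: chlorotrimethylsilane, C[Si](C)(C)Cl
Why: Kinetic α'-deprotonation of a vinylogous carbonate and O-silylation of the cross-conjugated enolate; allylic strain against the bulky dimethoxyvinyl group should favour the (Z)-enolate, as with aryl alkyl ketones, which turns the prenyl chain outward and keeps the s-cis diene accessible.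

Step 8
Reactants: 7 (2S)-2-[3-(tert-butyldimethylsilyloxy)-4-methoxyphenyl]-5-(phenylsulfinyl)-2,3-dihydro-4H-pyran-4-one; 13 (3Z)-1,1-dimethoxy-7-methyl-3-(trimethylsilyloxy)octa-1,3,6-triene
Product: 17 (2S)-3'-(tert-butyldimethylsilyloxy)-7-hydroxy-4',5-dimethoxy-8-prenylflavanone, via cis-fused cycloadduct 14 (not isolated), via 5,8-dihydro intermediate 15 (not isolated), via 7-O-trimethylsilyl flavanone 16 (not isolated)
Conditions: 13 (3 equiv), PhMe (1 M), 80 °C, sealed tube; then MeOH, PPTS (cat.), rt
Reagents that add atoms: none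
Why: Proposed new method: the prenyl-bearing diene terminus C4 of 13, made nucleophilic by the three oxygen donors, attacks the enone β-carbon C6 of 7 (future C8–C8a bond) while the ketene acetal carbon C1 closes on the sulfinyl-bearing C5 (future C5–C4a bond), so that six-membered ring A forms by an asynchronous, normal-demand, intermolecular [4+2] cycloaddition to give the cis-fused adduct 14. In 14 the sulfinyl group on C4a and H-8a are cis by necessity, which is the geometry of a thermal syn (Ei) sulfoxide elimination, so PhSOH should leave at the reaction temperature without base to give 15. Ionisation of one C5 methoxy group of 15 gives a cation stabilised by O1, the second methoxy group and the C7 silyloxy group, loss of H-8 aromatises it to 16, and methanolysis of the labile aryl TMS ether gives 17 with the hindered C5 oxygen already methylated and the aryl TBS ether intact. The closest known reaction types are the regioselective cycloaddition–aromatisation of 1,1-dialkoxy-3-silyloxydienes with haloquinones and halo-enones, the tandem cycloaddition–sulfoxide elimination of 2-sulfinyl enones and sulfinylquinones, and cycloadditions of chromones that carry an acceptor at C3; a 5-sulfinyl-2,3-dihydropyran-4-one has not been used in this way. No lasting stereocentre is created, since C4a, C8 and C8a become planar and sulfur leaves, and C2 is a spectator that stays (S) because the medium is never basic. The selectivity needed is regiochemical, and it is secured because the carbonyl and sulfinyl groups both make C6 the electrophilic end of the dienophile, which pairs with the nucleophilic C4 of the diene and puts the prenyl group on C8 and the acetal carbon at C5.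

Step 9
Reactants: 17 (2S)-3'-(tert-butyldimethylsilyloxy)-7-hydroxy-4',5-dimethoxy-8-prenylflavanone
Product: 18 (2S)-3'-(tert-butyldimethylsilyloxy)-4',5,7-trimethoxy-8-prenylflavanone
Conditions: Me3SiCHN2 (2 M in hexanes), PhMe/MeOH 4:1, 0 °C to rt; AcOH quench
Reagents that add atoms: (trimethylsilyl)diazomethane, C[Si](C)(C)C=[N+]=[N-]
Why: O-methylation of an acidic phenol (7-OH para to the C4 carbonyl) by a diazoalkane in methanol, free of base, so ring C is not opened to the chalcone and C2 keeps its configuration.

Step 10
Reactants: 18 (2S)-3'-(tert-butyldimethylsilyloxy)-4',5,7-trimethoxy-8-prenylflavanone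
Product: 19 (2S)-3'-hydroxy-4',5,7-trimethoxy-8-prenylflavanone (CNP0403319.1)
Conditions: Bu4NF, AcOH (1:1.2), THF, 0 °C
Reagents that add atoms: none
Why: Fluoride-induced cleavage of an aryl silyl ether; acetic acid buffers fluoride and the liberated phenoxide, which suppresses retro-oxa-Michael racemisation of the flavanone.

Compound list
1 | isovanillin | COc1ccc(C=O)cc1O | starting material
2 | 3-(tert-butyldimethylsilyloxy)-4-methoxybenzaldehyde | COc1ccc(C=O)cc1O[Si](C)(C)C(C)(C)C | intermediate
3 | (E)-1-methoxy-3-(trimethylsilyloxy)buta-1,3-diene | CO/C=C/C(=C)O[Si](C)(C)C | starting material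
4 | (S,E)-5-[3-(tert-butyldimethylsilyloxy)-4-methoxyphenyl]-1-methoxy-5-(trimethylsilyloxy)pent-1-en-3-one | COc1ccc([C@@H](O[Si](C)(C)C)CC(=O)/C=C/OC)cc1O[Si](C)(C)C(C)(C)C | intermediate
5 | (S)-2-[3-(tert-butyldimethylsilyloxy)-4-methoxyphenyl]-2,3-dihydro-4H-pyran-4-one | COc1ccc([C@@H]2CC(=O)C=CO2)cc1O[Si](C)(C)C(C)(C)C | intermediate
6 | (S)-2-[3-(tert-butyldimethylsilyloxy)-4-methoxyphenyl]-5-(phenylthio)-2,3-dihydro-4H-pyran-4-one | COc1ccc([C@@H]2CC(=O)C(Sc3ccccc3)=CO2)cc1O[Si](C)(C)C(C)(C)C | intermediate
7 | (2S)-2-[3-(tert-butyldimethylsilyloxy)-4-methoxyphenyl]-5-(phenylsulfinyl)-2,3-dihydro-4H-pyran-4-one, both epimers at sulfur | COc1ccc([C@@H]2CC(=O)C(S(=O)c3ccccc3)=CO2)cc1O[Si](C)(C)C(C)(C)C | intermediate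
8 | 5-methylhex-4-enoic acid | CC(C)=CCCC(=O)O | starting material
9 | 5-methylhex-4-enoyl chloride | CC(C)=CCCC(=O)Cl | intermediate
10 | 1,1-dimethoxyethene | C=C(OC)OC | starting material
11 | 1,1-dimethoxy-7-methylocta-1,6-dien-3-one | COC(OC)=CC(=O)CCC=C(C)C | intermediate
12 | lithium (3Z)-1,1-dimethoxy-7-methylocta-1,3,6-trien-3-olate | COC(OC)=C/C([O-])=C/CC=C(C)C.[Li+] | intermediate
13 | (3Z)-1,1-dimethoxy-7-methyl-3-(trimethylsilyloxy)octa-1,3,6-triene | COC(OC)=C/C(O[Si](C)(C)C)=C/CC=C(C)C | intermediate
14 | (2S)-3'-(tert-butyldimethylsilyloxy)-4',5,5-trimethoxy-4a-(phenylsulfinyl)-8-prenyl-7-(trimethylsilyloxy)-4a,5,8,8a-tetrahydroflavanone, cis ring fusion; C4a, C8, C8a and S left open because all are erased | COc1ccc([C@@H]2CC(=O)C3(S(=O)c4ccccc4)C(OC)(OC)C=C(O[Si](C)(C)C)C(CC=C(C)C)C3O2)cc1O[Si](C)(C)C(C)(C)C | intermediate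
15 | (2S)-3'-(tert-butyldimethylsilyloxy)-4',5,5-trimethoxy-8-prenyl-7-(trimethylsilyloxy)-5,8-dihydroflavanone, C8 left open | COc1ccc([C@@H]2CC(=O)C3=C(O2)C(CC=C(C)C)C(O[Si](C)(C)C)=CC3(OC)OC)cc1O[Si](C)(C)C(C)(C)C | intermediate
16 | (2S)-3'-(tert-butyldimethylsilyloxy)-4',5-dimethoxy-8-prenyl-7-(trimethylsilyloxy)flavanone | COc1ccc([C@@H]2CC(=O)c3c(OC)cc(O[Si](C)(C)C)c(CC=C(C)C)c3O2)cc1O[Si](C)(C)C(C)(C)C | intermediate
17 | (2S)-3'-(tert-butyldimethylsilyloxy)-7-hydroxy-4',5-dimethoxy-8-prenylflavanone | COc1ccc([C@@H]2CC(=O)c3c(OC)cc(O)c(CC=C(C)C)c3O2)cc1O[Si](C)(C)C(C)(C)C | intermediate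
18 | (2S)-3'-(tert-butyldimethylsilyloxy)-4',5,7-trimethoxy-8-prenylflavanone | COc1ccc([C@@H]2CC(=O)c3c(OC)cc(OC)c(CC=C(C)C)c3O2)cc1O[Si](C)(C)C(C)(C)C | intermediate
19 | (2S)-3'-hydroxy-4',5,7-trimethoxy-8-prenylflavanone | COc1ccc([C@@H]2CC(=O)c3c(OC)cc(OC)c(CC=C(C)C)c3O2)cc1O | target

Total step count: 10. Longest linear sequence: 7 steps (steps 1, 2, 3, 4, 8, 9 and 10, from isovanillin). The diene branch (steps 5–7) is convergent.

Steps most likely to fail

Step 8 (the step beyond known chemistry).
- The donor oxygen O1 may leave the enone too unreactive.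
- A stepwise Michael addition may be followed by expulsion of O1 and opening of ring C.
- Silyl transfer to the sulfoxide oxygen may start a Pummerer-type decomposition.
- Sulfenylating by-products may attack the electron-rich ring A once the excess diene is consumed.

High pressure (about 12 kbar, CH2Cl2, rt) is the first adjustment, but it changes only the conditions. The fallback uses known chemistry, sets out from 1 and comes back at 19. Commercial 2'-hydroxy-4',6'-dimethoxyacetophenone is C-prenylated ortho to the phenoxide (prenyl bromide, KOH, MeOH) to 1-[2-hydroxy-4,6-dimethoxy-3-(3-methylbut-2-enyl)phenyl]ethanone F1. Claisen–Schmidt condensation of this ketone with 1 (excess KOH, EtOH, rt) gives (E)-2',3-dihydroxy-4,4',6'-trimethoxy-3'-prenylchalcone F2. NaOAc in refluxing EtOH closes ring C by oxa-Michael addition to racemic 3'-hydroxy-4',5,7-trimethoxy-8-prenylflavanone F3. Kinetic resolution by asymmetric transfer hydrogenation (RuCl(p-cymene)[(R,R)-TsDPEN], HCO2H/Et3N, EtOAc, rt, to half conversion) should reduce the (2R)-ketone to cis-(2R,4R)-3'-hydroxy-4',5,7-trimethoxy-8-prenylflavan-4-ol F4. This leaves 19, which is separated by chromatography.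

Step 6. Chloride-induced demethylation of the acylated oxocarbenium ion, or self-condensation of the enolisable acid chloride, may outrun proton loss. The fallback sets out from 10 and comes back at 11. Compound 10 is acylated with acetyl chloride, the parent case of this reaction, to 4,4-dimethoxybut-3-en-2-one F5. LiN(iPr)2 (THF, −78 °C) converts it into lithium 4,4-dimethoxybuta-1,3-dien-2-olate F6. Prenyl bromide alkylates this enolate at the α'-carbon to give 11. The chain is thus attached by enolate alkylation, and 8 and 9 are not needed.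

Step 3. Sulfenylation may stray to the electron-rich ring B, or the liberated acid may open ring C. The fallback sets out from 5 and comes back at 6. α-Bromination with NBS (CH2Cl2, 0 °C) gives (S)-5-bromo-2-[3-(tert-butyldimethylsilyloxy)-4-methoxyphenyl]-2,3-dihydro-4H-pyran-4-one F7. Palladium-catalysed C–S cross-coupling with PhSH (Pd2(dba)3, Xantphos, iPr2NEt, dioxane, 80 °C) then gives 6.

Further compounds
F1 | step 8 | 1-[2-hydroxy-4,6-dimethoxy-3-(3-methylbut-2-enyl)phenyl]ethanone | CC(=O)c1c(O)c(CC=C(C)C)c(OC)cc1OC
F2 | step 8 | (E)-2',3-dihydroxy-4,4',6'-trimethoxy-3'-prenylchalcone | COc1ccc(/C=C/C(=O)c2c(O)c(CC=C(C)C)c(OC)cc2OC)cc1O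
F3 | step 8 | racemic 3'-hydroxy-4',5,7-trimethoxy-8-prenylflavanone | COc1ccc(C2CC(=O)c3c(OC)cc(OC)c(CC=C(C)C)c3O2)cc1O
F4 | step 8 | cis-(2R,4R)-3'-hydroxy-4',5,7-trimethoxy-8-prenylflavan-4-ol | COc1ccc([C@H]2C[C@@H](O)c3c(OC)cc(OC)c(CC=C(C)C)c3O2)cc1O
F5 | step 6 | 4,4-dimethoxybut-3-en-2-one | COC(OC)=CC(C)=O
F6 | step 6 | lithium 4,4-dimethoxybuta-1,3-dien-2-olate | COC(OC)=CC(=C)[O-].[Li+]
F7 | step 3 | (S)-5-bromo-2-[3-(tert-butyldimethylsilyloxy)-4-methoxyphenyl]-2,3-dihydro-4H-pyran-4-one | COc1ccc([C@@H]2CC(=O)C(Br)=CO2)cc1O[Si](C)(C)C(C)(C)C
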